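Larch and ash hold what can be read before this flask, so set them beside its charge and the questions.

| flask | substrate | remark | time |
|---|---|---|---|
| larch | 0.67 M | run made earlier |  |
| ash | 1.5 M | run made earlier |  |
| flask | 1.0 M |  | 5.0 h |

| run | time / h | target / % | isomer of the product / % | substrate / % |
|---|---|---|---|---|
| larch | 0.250 | 16 | 82 | 0 |
| larch | 0.417 | 29 | 73 | 4 |
| larch | 0.833 | 49 | 54 | 0 |
| larch | 1.50 | 58 | 41 | 5 |
| larch | 3.00 | 68 | 29 | 1 |
| ash | 0.250 | 20 | 80 | 1 |
| ash | 0.833 | 52 | 48 | 2 |
| ash | 1.33 | 65 | 31 | 1 |
| ash | 2.00 | 77 | 22 | 0 |
| ash | 3.00 | 84 | 15 | 1 |

(standard deviation of a reading: 2 percentage points)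

1. share of target in target plus isomer of the product at 3.0 s
2. share of target in target plus isomer of the product at 5.0 h
3. which of target and isomer of the product there is more of at 5.0 h

- what was read earlier has a scatter of 2 percentage points, one standard deviation
- a reading or a percentage of target counts all its forms, free or not

Check each number for what an error in it would change at 5.0 h. Leave substrate aside: at the first readings it stands at 0% in larch and 1% in ash, with a scatter of 2 percentage points. Isomer comes first and target later, with 82% against 16% at the first larch reading.

The last isomer readings carry the weight. Turn them into amounts per litre: larch ends at 0.194 M and ash at 0.225 M, though ash was charged twice as heavily. Freeze that amount. The gap between the two is 3.07% of this flask's charge, and that is how far the answer moves between them. Their mean, 0.210 M, is the isomer level: the isomer per litre left at the last reading of these runs. But isomer in ash still fell from 22% to 15% over its last stretch, so the level may read high.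

My reckoning takes one minus the level over the charge, which gives 79.0% target in this flask at 5.0 h.

The forecast gives 0.1% (0% to 3%) at 3.0 s, 83% (78% to 87%) at 5.0 h, and target ahead. Its ground is this: “This suggests target is being sequestered, through aggregation or precipitation, above a fixed isomer level”. Its level is 0.165 M, so its share stands higher than mine.

The flask gives 2.36% at 3.0 s and 79.7% at 5.0 h, with target ahead.

    substrate → target (k = 0.0947 min⁻¹)
    crystals ⇌ target, rate k2*(cs2 - [target]) while solid is left; crystals form when [target] > cs2 (solubility = 0.0590 M, k = 3.36 min⁻¹)
    target ⇌ isomer of the product (K = 3.40, k = 0.0664 min⁻¹)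
    other conformer → isomer of the product (k = 1.29 min⁻¹)
    substrate ⇌ other conformer, settled at all times (K = 3.10)

At 5.00 h crystals make up 73.8% of the flask's charge, counted in target. Dissolved target stands near its solubility of 0.059 M, and 3.4 times that is 0.201 M, beside the 0.203 M of isomer the flask holds. Carry the isomer level to the neighbouring flask charged with 0.60 M, time held: one minus 0.210 M over that charge gives 65.0%. That neighbour holds crystals at 56.5% of its charge and isomer at 33.6%, and its share of target comes to 66.4%.

All runs are simulated from invented constants; noise was put on by code.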